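**Retrosynthetic overview**
- The 14-membered ring is closed last, at the C(=O)CH2–C(Me)= bond, by a Pd-catalysed coupling of a zinc ketone enolate (from a bromomethyl ketone) with an (E)-alkenyl bromide.
- The bromomethyl ketone comes from a lactone carboxylic acid (one-carbon homologation); the trans-2,5-oxolane comes from a (Z)-trisubstituted alkene by asymmetric epoxidation and 5-exo opening by the secondary hydroxyl.
- That alkene is made by a B-alkyl Suzuki–Miyaura union of fragment West (γ-lactone with a (Z)-alkenyl iodide) and fragment East (allylic alcohol with an (E)-alkenyl bromide).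
- Fragment West: anti-aldol–lactonisation of a succinate imide with (Z)-3-iodobut-2-enal, then trans α-methylation.
- Fragment East: asymmetric (Z)-crotylboration of a silylpropynal, then B-alkyl Suzuki coupling with (E)-2-bromo-1-iodopropene. Ring order: γ-lactone, oxolane, macrocycle.

Assumption: the given SMILES defines the target completely (E-alkene, seven stereocentres); the hydroxy ketone is drawn open-chain although it may equilibrate with its cyclic hemiketal.

**Fragment West**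

Step 1
Reactants: 1 but-2-yn-1-ol
Product: 3 (Z)-3-iodobut-2-en-1-ol, via sodium alkenylalanate 2 (not isolated)
Conditions: NaAlH2(OCH2CH2OMe)2, THF, 0 → 23 °C; then I2, THF, −78 → 0 °C
Reagents that add atoms: iodine, [I][I]
Why: Hydroxyl-directed trans-hydroalumination places Al on C3 in a five-membered alanate and iodinolysis with retention fixes the (Z)-alkenyl iodide (hydroalumination–iodination of a propargylic alcohol).

Step 2
Reactants: 3 (Z)-3-iodobut-2-en-1-ol
Product: 4 (Z)-3-iodobut-2-enal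
Conditions: MnO2, CH2Cl2, 23 °C, dark
Reagents that add atoms: none
Why: MnO2 oxidises the allylic alcohol to the enal under neutral conditions that do not isomerise the (Z)-iodoalkene (allylic oxidation).

Step 3
Reactants: 5 succinic anhydride
Product: 6 4-methoxy-4-oxobutanoic acid
Conditions: MeOH, 65 °C
Reagents that add atoms: methanol, CO
Why: Methanolysis of the symmetrical cyclic anhydride gives the monoester cleanly (anhydride ring opening).

Step 4
Reactants: 6 4-methoxy-4-oxobutanoic acid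
Product: 8 methyl 4-[(4S)-4-benzyl-2-oxo-1,3-oxazolidin-3-yl]-4-oxobutanoate, via mixed pivalic anhydride 7 (not isolated)
Conditions: t-BuCOCl, Et3N, THF, −20 °C; then (S)-4-benzyl-1,3-oxazolidin-2-one, LiCl, −20 → 23 °C
Reagents that add atoms: (S)-4-benzyl-1,3-oxazolidin-2-one, O=C1N[C@@H](Cc2ccccc2)CO1
Why: The mixed anhydride acylates the oxazolidinone nitrogen at the less hindered carbonyl under LiCl/Et3N activation (mixed-anhydride N-acylation).

Step 5
Reactants: 8 methyl 4-[(4S)-4-benzyl-2-oxo-1,3-oxazolidin-3-yl]-4-oxobutanoate; 4 (Z)-3-iodobut-2-enal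
Product: 11 (4S)-4-benzyl-3-{[(2S,3R)-2-[(Z)-2-iodoprop-1-en-1-yl]-5-oxooxolan-3-yl]carbonyl}-1,3-oxazolidin-2-one, via silyl aldol adduct 9 (not isolated), via hydroxy ester 10 (not isolated)
Conditions: MgCl2 (20 mol %), Et3N, Me3SiCl, EtOAc, 0 → 23 °C; then 1 M HCl, THF, 23 °C
Reagents that add atoms: none
Why: Soft enolisation gives the chelated magnesium (Z)-enolate, which adds to the enal on the face away from the benzyl group to set the anti pair (oxolane C3 R, C2 S), and the freed γ-hydroxy ester closes to the cis-2,3-disubstituted lactone (Evans MgCl2-catalysed anti-aldol, then lactonisation).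

Step 6
Reactants: 11 lactone imide
Product: 13 (2S,3R)-2-[(Z)-2-iodoprop-1-en-1-yl]-5-oxooxolane-3-carboxylic acid, via lithium peroxycarboxylate 12 (not isolated)
Conditions: LiOH, H2O2, THF/H2O, 0 °C; then Na2SO3; then 1 M HCl to pH 2
Reagents that add atoms: hydrogen peroxide, OO
Why: Hydroperoxide attacks the exocyclic imide carbonyl selectively and releases the auxiliary without opening the lactone or epimerising C3 (LiOH/H2O2 auxiliary cleavage).

Step 7
Reactants: 13 lactone acid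
Product: 15 (2S,3R,4R)-2-[(Z)-2-iodoprop-1-en-1-yl]-4-methyl-5-oxooxolane-3-carboxylic acid, via dilithium enolate carboxylate 14 (not isolated)
Conditions: LiN(SiMe3)2 (2.2 equiv), THF, −78 °C; then MeI, −78 → −40 °C; 1 M HCl
Reagents that add atoms: iodomethane, IC
Why: The carboxylate protects C3 from deprotonation and the lactone enolate is methylated anti to both the C3 carboxylate and the C2 alkenyl group, setting C4 (R) trans to the carboxyl (substrate-controlled enolate alkylation of a paraconic-type dianion).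

Step 8
Reactants: 15 α-methyl lactone acid
Product: 16 tert-butyl (2S,3R,4R)-2-[(Z)-2-iodoprop-1-en-1-yl]-4-methyl-5-oxooxolane-3-carboxylate
Conditions: t-BuOC(=NH)CCl3, BF3·OEt2 (5 mol %), CH2Cl2/cyclohexane, 23 °C
Reagents that add atoms: tert-butyl 2,2,2-trichloroacetimidate, CC(C)(C)OC(=N)C(Cl)(Cl)Cl
Why: Acid-catalysed tert-butylation esterifies the acid without base, so the epimerisable C3 is untouched (trichloroacetimidate esterification).

**Fragment East**

Step 9
Reactants: 17 propyne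
Product: 18 (E)-2-bromo-1-iodoprop-1-ene
Conditions: IBr, CH2Cl2, −78 → 0 °C
Reagents that add atoms: iodine monobromide, IBr
Why: Electrophilic anti addition puts iodine on the terminal carbon and bromide on the internal carbon, giving the (E)-dihalide (Markovnikov halogenation of an alkyne).

Step 10
Reactants: 19 (Z)-but-2-ene; 20 3-(trimethylsilyl)prop-2-ynal
Product: 25 (3S,4R)-4-methyl-1-(trimethylsilyl)hex-5-en-1-yn-3-ol, via (Z)-crotylpotassium 21 (not isolated), via potassium crotylmethoxyborate 22 (not isolated), via (Z)-crotylborane 23 (not isolated), via borinate 24 (not isolated)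
Conditions: KOt-Bu, n-BuLi, THF, −78 → −45 °C; (−)-Ipc2BOMe, −78 °C; BF3·OEt2, −78 °C; then 20, −78 °C; then HOCH2CH2NH2, Et2O, 23 °C
Reagents that add atoms: none
Why: The (Z)-crotylborane adds through a chair transition state to the Si face of the aldehyde under control of the isopinocampheyl groups from (+)-α-pinene, setting C3 (S) and C4 (R) syn (Brown asymmetric crotylboration).

Step 11
Reactants: 25 (3S,4R)-4-methyl-1-(trimethylsilyl)hex-5-en-1-yn-3-ol; 18 (E)-2-bromo-1-iodoprop-1-ene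
Product: 27 (3S,4R,7E)-8-bromo-4-methyl-1-(trimethylsilyl)non-7-en-1-yn-3-ol, via bis(9-BBN) adduct 26 (not isolated)
Conditions: 9-BBN (2.5 equiv), THF, 0 → 23 °C; then 18, Pd(dppf)Cl2 (5 mol %), AsPh3, 3 M aq K3PO4, DMF, 23 °C
Reagents that add atoms: none
Why: 9-BBN hydroborates only the terminal alkene and the primary alkylborane couples at the C–I bond, which adds to zerovalent palladium far faster than the internal C–Br bond, with retention of geometry (B-alkyl Suzuki–Miyaura coupling).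

Step 12
Reactants: 27 silyl alkyne
Product: 28 (3S,4R,7E)-8-bromo-4-methylnon-7-en-1-yn-3-ol
Conditions: K2CO3 (cat.), MeOH, 23 °C
Reagents that add atoms: none
Why: Methoxide cleaves the C(sp)–Si bond selectively (protodesilylation of a silylalkyne).

Step 13
Reactants: 28 terminal alkyne
Product: 29 (3R,4R,7E)-8-bromo-4-methylnona-1,7-dien-3-ol
Conditions: H2 (1 atm), Pd/CaCO3/Pb(OAc)2, quinoline, EtOAc, 23 °C
Reagents that add atoms: none
Why: The poisoned Pd catalyst stops at the alkene and leaves the alkenyl bromide alone (Lindlar semihydrogenation).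

**Union and endgame**

Step 14
Reactants: 29 (3R,4R,7E)-8-bromo-4-methylnona-1,7-dien-3-ol; 16 tert-butyl (2S,3R,4R)-2-[(Z)-2-iodoprop-1-en-1-yl]-4-methyl-5-oxooxolane-3-carboxylate
Product: 31 tert-butyl (2R,3R,4R)-2-[(1Z,5R,6R,9E)-10-bromo-5-hydroxy-2,6-dimethylundeca-1,9-dien-1-yl]-4-methyl-5-oxooxolane-3-carboxylate, via alkylborane 30 (not isolated)
Conditions: 29 (1.3 equiv), 9-BBN (3 equiv), THF, 0 → 23 °C; then 16, Pd(dppf)Cl2 (10 mol %), AsPh3, 3 M aq K3PO4, DMF, 23 °C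
Reagents that add atoms: none
Why: Anti-Markovnikov hydroboration of the vinyl group and coupling of the alkylborane with the (Z)-alkenyl iodide proceed with retention to the (Z)-trisubstituted alkene, while the alkenyl bromide and, with the weak donor AsPh3 at 23 °C, the allylic lactone survive (B-alkyl Suzuki–Miyaura fragment coupling).

Step 15
Reactants: 31 (Z)-alkene
Product: 33 tert-butyl (2S,3R,4R)-2-[(R)-{(2R,5R)-5-[(2R,5E)-6-bromohept-5-en-2-yl]-2-methyloxolan-2-yl}(hydroxy)methyl]-4-methyl-5-oxooxolane-3-carboxylate, via epoxide 32 (not isolated)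
Conditions: D-fructose-derived Shi ketone (30 mol %), KHSO5, K2CO3, Bu4NHSO4, MeCN/(MeO)2CH2/aq Na2B4O7 buffer, 0 °C; then CSA (10 mol %), CH2Cl2, 0 → 23 °C
Reagents that add atoms: potassium peroxymonosulfate, [K+].[O-]S(=O)(=O)OO
Why: The chiral dioxirane epoxidises the only electron-rich alkene through the spiro transition state to the (2R,3S)-oxirane, and the secondary hydroxyl opens it 5-exo at the tertiary carbon with inversion, giving the quaternary oxolane centre (R), the trans-2,5 relationship and the (R)-carbinol (Shi epoxidation, then acid-catalysed epoxide-opening cyclisation).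

Step 16
Reactants: 33 oxolane alcohol
Product: 36 (2S,3R,4R)-2-[(R)-{(2R,5R)-5-[(2R,5E)-6-bromohept-5-en-2-yl]-2-methyloxolan-2-yl}(tert-butyldimethylsilyloxy)methyl]-4-methyl-5-oxooxolane-3-carboxylic acid, via TBS ether tert-butyl ester 34 (not isolated), via trimethylsilyl ester 35 (not isolated)
Conditions: TBSOTf, 2,6-lutidine, CH2Cl2, −78 → 0 °C; then Me3SiOTf, 0 → 23 °C; then pH 5 buffer, THF
Reagents that add atoms: tert-butyldimethylsilyl trifluoromethanesulfonate, CC(C)(C)[Si](C)(C)OS(=O)(=O)C(F)(F)F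
Why: The hindered alcohol is silylated first, Me3SiOTf then converts the tert-butyl ester into the labile silyl ester with loss of isobutene, and work-up frees the acid while the TBS ether stays (O-silylation and silyl triflate cleavage of a tert-butyl ester).

Step 17
Reactants: 36 TBS-protected acid
Product: 39 (3R,4R,5S)-4-(2-bromoacetyl)-5-[(R)-{(2R,5R)-5-[(2R,5E)-6-bromohept-5-en-2-yl]-2-methyloxolan-2-yl}(tert-butyldimethylsilyloxy)methyl]-3-methyloxolan-2-one, via acid chloride 37 (not isolated), via diazoketone 38 (not isolated)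
Conditions: Me2C=C(Cl)NMe2, CH2Cl2, 0 °C; then Me3SiCHN2, MeCN, 0 °C; then HBr (33% in AcOH), −20 °C
Reagents that add atoms: (trimethylsilyl)diazomethane, C[Si](C)(C)C=[N+]=[N-]; hydrogen bromide, Br
Why: The acid chloride made under neutral conditions acylates the diazoalkane and HBr turns the diazoketone into the bromomethyl ketone with loss of N2, all without base, so the β-acyloxy ketone cannot eliminate or epimerise (diazoketone formation and hydrobromination, Nierenstein-type).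

Step 18
Reactants: 39 bromomethyl ketone
Product: 41 tert-butyldimethylsilyl ether of the target macrocycle, via zinc enolate 40 (not isolated)
Conditions: Zn (activated, 5 equiv), [PdBr(P(t-Bu)3)]2 (5 mol %), THF, 45 °C, 39 added by syringe pump over 12 h (1 mM final); pH 7 buffer
Reagents that add atoms: none
Why: Proposed new method: Zn inserts only into the activated C–Br bond of the bromomethyl ketone to give a regiodefined, weakly basic zinc enolate, zerovalent palladium bearing P(t-Bu)3 adds oxidatively to the alkenyl bromide at the other chain end, and intramolecular transmetalation followed by C–C reductive elimination under slow-addition high dilution closes the 14-membered ring with retention of the (E)-alkene and without enolising the base-sensitive β-acyloxy ketone; the closest known reaction type is the intermolecular Pd-catalysed α-arylation and α-alkenylation of Reformatsky-type zinc enolates (a Negishi-type enolate coupling), which has not been used for a ketone enolate or for macrocyclisation.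

Step 19
Reactants: 41 silyl ether of the macrocycle
Product: 42 CNP0386136.3
Conditions: HF·pyridine, pyridine, THF, 0 → 23 °C
Reagents that add atoms: none
Why: Buffered fluoride cleaves the Si–O bond without touching the β,γ-unsaturated ketone or the lactone (silyl ether deprotection).

**Compound list**
1 | but-2-yn-1-ol | CC#CCO | starting material
2 | sodium 2,2-bis(2-methoxyethoxy)-3-methyl-2,5-dihydro-1,2-oxaluminol-2-uide (cyclic alkenylalanate) | [Na+].CC1=CCO[Al-]1(OCCOC)OCCOC | intermediate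
3 | (Z)-3-iodobut-2-en-1-ol | I/C(C)=C\CO | intermediate
4 | (Z)-3-iodobut-2-enal | I/C(C)=C\C=O | intermediate
5 | succinic anhydride | O=C1CCC(=O)O1 | starting material
6 | 4-methoxy-4-oxobutanoic acid | COC(=O)CCC(=O)O | intermediate
7 | 4-methoxy-4-oxobutanoic 2,2-dimethylpropanoic anhydride | COC(=O)CCC(=O)OC(=O)C(C)(C)C | intermediate
8 | methyl 4-[(4S)-4-benzyl-2-oxo-1,3-oxazolidin-3-yl]-4-oxobutanoate | COC(=O)CCC(=O)N1[C@@H](Cc2ccccc2)COC1=O | intermediate
9 | methyl (3R,4S,5Z)-3-{[(4S)-4-benzyl-2-oxo-1,3-oxazolidin-3-yl]carbonyl}-6-iodo-4-[(trimethylsilyl)oxy]hept-5-enoate | I/C(C)=C\[C@@H](O[Si](C)(C)C)[C@@H](CC(=O)OC)C(=O)N1[C@@H](Cc2ccccc2)COC1=O | intermediate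
10 | methyl (3R,4S,5Z)-3-{[(4S)-4-benzyl-2-oxo-1,3-oxazolidin-3-yl]carbonyl}-4-hydroxy-6-iodohept-5-enoate | I/C(C)=C\[C@@H](O)[C@@H](CC(=O)OC)C(=O)N1[C@@H](Cc2ccccc2)COC1=O | intermediate
11 | (4S)-4-benzyl-3-{[(2S,3R)-2-[(Z)-2-iodoprop-1-en-1-yl]-5-oxooxolan-3-yl]carbonyl}-1,3-oxazolidin-2-one | I/C(C)=C\[C@H]1OC(=O)C[C@H]1C(=O)N2[C@@H](Cc3ccccc3)COC2=O | intermediate
12 | lithium (2S,3R)-2-[(Z)-2-iodoprop-1-en-1-yl]-5-oxooxolane-3-carboperoxoate | [Li+].I/C(C)=C\[C@H]1OC(=O)C[C@H]1C(=O)O[O-] | intermediate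
13 | (2S,3R)-2-[(Z)-2-iodoprop-1-en-1-yl]-5-oxooxolane-3-carboxylic acid | I/C(C)=C\[C@H]1OC(=O)C[C@H]1C(=O)O | intermediate
14 | dilithium (2S,3R)-2-[(Z)-2-iodoprop-1-en-1-yl]-5-oxido-2,3-dihydrofuran-3-carboxylate | [Li+].[Li+].I/C(C)=C\[C@H]1OC([O-])=C[C@H]1C(=O)[O-] | intermediate
15 | (2S,3R,4R)-2-[(Z)-2-iodoprop-1-en-1-yl]-4-methyl-5-oxooxolane-3-carboxylic acid | I/C(C)=C\[C@H]1OC(=O)[C@H](C)[C@H]1C(=O)O | intermediate
16 | tert-butyl (2S,3R,4R)-2-[(Z)-2-iodoprop-1-en-1-yl]-4-methyl-5-oxooxolane-3-carboxylate (fragment West) | I/C(C)=C\[C@H]1OC(=O)[C@H](C)[C@H]1C(=O)OC(C)(C)C | intermediate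
17 | propyne | CC#C | starting material
18 | (E)-2-bromo-1-iodoprop-1-ene | C/C(Br)=C\I | intermediate
19 | (Z)-but-2-ene | C/C=C\C | starting material
20 | 3-(trimethylsilyl)prop-2-ynal | C[Si](C)(C)C#CC=O | starting material
21 | (Z)-but-2-en-1-ylpotassium | C/C=C\C[K] | intermediate
22 | potassium (Z)-but-2-en-1-yl(methoxy)bis(isopinocampheyl)borate | [K+].C/C=C\C[B-](OC)([C@H]1[C@H](C)[C@H]2C[C@@H](C1)C2(C)C)[C@H]1[C@H](C)[C@H]2C[C@@H](C1)C2(C)C | intermediate
23 | (Z)-but-2-en-1-ylbis(isopinocampheyl)borane, Ipc groups from (+)-α-pinene | C/C=C\CB([C@H]1[C@H](C)[C@H]2C[C@@H](C1)C2(C)C)[C@H]1[C@H](C)[C@H]2C[C@@H](C1)C2(C)C | intermediate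
24 | (3S,4R)-4-methyl-1-(trimethylsilyl)hex-5-en-1-yn-3-yl bis(isopinocampheyl)borinate | C=C[C@@H](C)[C@H](OB([C@H]1[C@H](C)[C@H]2C[C@@H](C1)C2(C)C)[C@H]1[C@H](C)[C@H]2C[C@@H](C1)C2(C)C)C#C[Si](C)(C)C | intermediate
25 | (3S,4R)-4-methyl-1-(trimethylsilyl)hex-5-en-1-yn-3-ol | C=C[C@@H](C)[C@H](O)C#C[Si](C)(C)C | intermediate
26 | 9-[(3R,4S)-4-(9-borabicyclo[3.3.1]nonan-9-yloxy)-3-methyl-6-(trimethylsilyl)hex-5-yn-1-yl]-9-borabicyclo[3.3.1]nonane | B1(C2CCCC1CCC2)CC[C@@H](C)[C@H](OB1C2CCCC1CCC2)C#C[Si](C)(C)C | intermediate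
27 | (3S,4R,7E)-8-bromo-4-methyl-1-(trimethylsilyl)non-7-en-1-yn-3-ol | C/C(Br)=C\CC[C@@H](C)[C@H](O)C#C[Si](C)(C)C | intermediate
28 | (3S,4R,7E)-8-bromo-4-methylnon-7-en-1-yn-3-ol | C/C(Br)=C\CC[C@@H](C)[C@H](O)C#C | intermediate
29 | (3R,4R,7E)-8-bromo-4-methylnona-1,7-dien-3-ol (fragment East) | C/C(Br)=C\CC[C@@H](C)[C@H](O)C=C | intermediate
30 | 9-[(3R,4R,7E)-3-(9-borabicyclo[3.3.1]nonan-9-yloxy)-8-bromo-4-methylnon-7-en-1-yl]-9-borabicyclo[3.3.1]nonane | C/C(Br)=C\CC[C@@H](C)[C@H](OB1C2CCCC1CCC2)CCB1C2CCCC1CCC2 | intermediate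
31 | tert-butyl (2R,3R,4R)-2-[(1Z,5R,6R,9E)-10-bromo-5-hydroxy-2,6-dimethylundeca-1,9-dien-1-yl]-4-methyl-5-oxooxolane-3-carboxylate | C/C(Br)=C\CC[C@@H](C)[C@H](O)CC/C(C)=C\[C@H]1OC(=O)[C@H](C)[C@H]1C(=O)OC(C)(C)C | intermediate
32 | tert-butyl (2S,3R,4R)-2-[(2R,3S)-3-[(3R,4R,7E)-8-bromo-3-hydroxy-4-methylnon-7-en-1-yl]-3-methyloxiran-2-yl]-4-methyl-5-oxooxolane-3-carboxylate | C/C(Br)=C\CC[C@@H](C)[C@H](O)CC[C@]1(C)O[C@@H]1[C@H]2OC(=O)[C@H](C)[C@H]2C(=O)OC(C)(C)C | intermediate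
33 | tert-butyl (2S,3R,4R)-2-[(R)-{(2R,5R)-5-[(2R,5E)-6-bromohept-5-en-2-yl]-2-methyloxolan-2-yl}(hydroxy)methyl]-4-methyl-5-oxooxolane-3-carboxylate | C/C(Br)=C\CC[C@@H](C)[C@H]1CC[C@@](C)(O1)[C@H](O)[C@H]2OC(=O)[C@H](C)[C@H]2C(=O)OC(C)(C)C | intermediate
34 | tert-butyl (2S,3R,4R)-2-[(R)-{(2R,5R)-5-[(2R,5E)-6-bromohept-5-en-2-yl]-2-methyloxolan-2-yl}(tert-butyldimethylsilyloxy)methyl]-4-methyl-5-oxooxolane-3-carboxylate | C/C(Br)=C\CC[C@@H](C)[C@H]1CC[C@@](C)(O1)[C@H](O[Si](C)(C)C(C)(C)C)[C@H]2OC(=O)[C@H](C)[C@H]2C(=O)OC(C)(C)C | intermediate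
35 | trimethylsilyl (2S,3R,4R)-2-[(R)-{(2R,5R)-5-[(2R,5E)-6-bromohept-5-en-2-yl]-2-methyloxolan-2-yl}(tert-butyldimethylsilyloxy)methyl]-4-methyl-5-oxooxolane-3-carboxylate | C/C(Br)=C\CC[C@@H](C)[C@H]1CC[C@@](C)(O1)[C@H](O[Si](C)(C)C(C)(C)C)[C@H]2OC(=O)[C@H](C)[C@H]2C(=O)O[Si](C)(C)C | intermediate
36 | (2S,3R,4R)-2-[(R)-{(2R,5R)-5-[(2R,5E)-6-bromohept-5-en-2-yl]-2-methyloxolan-2-yl}(tert-butyldimethylsilyloxy)methyl]-4-methyl-5-oxooxolane-3-carboxylic acid | C/C(Br)=C\CC[C@@H](C)[C@H]1CC[C@@](C)(O1)[C@H](O[Si](C)(C)C(C)(C)C)[C@H]2OC(=O)[C@H](C)[C@H]2C(=O)O | intermediate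
37 | (2S,3R,4R)-2-[(R)-{(2R,5R)-5-[(2R,5E)-6-bromohept-5-en-2-yl]-2-methyloxolan-2-yl}(tert-butyldimethylsilyloxy)methyl]-4-methyl-5-oxooxolane-3-carbonyl chloride | C/C(Br)=C\CC[C@@H](C)[C@H]1CC[C@@](C)(O1)[C@H](O[Si](C)(C)C(C)(C)C)[C@H]2OC(=O)[C@H](C)[C@H]2C(=O)Cl | intermediate
38 | (3R,4R,5S)-5-[(R)-{(2R,5R)-5-[(2R,5E)-6-bromohept-5-en-2-yl]-2-methyloxolan-2-yl}(tert-butyldimethylsilyloxy)methyl]-4-(2-diazoacetyl)-3-methyloxolan-2-one | C/C(Br)=C\CC[C@@H](C)[C@H]1CC[C@@](C)(O1)[C@H](O[Si](C)(C)C(C)(C)C)[C@H]2OC(=O)[C@H](C)[C@H]2C(=O)C=[N+]=[N-] | intermediate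
39 | (3R,4R,5S)-4-(2-bromoacetyl)-5-[(R)-{(2R,5R)-5-[(2R,5E)-6-bromohept-5-en-2-yl]-2-methyloxolan-2-yl}(tert-butyldimethylsilyloxy)methyl]-3-methyloxolan-2-one | C/C(Br)=C\CC[C@@H](C)[C@H]1CC[C@@](C)(O1)[C@H](O[Si](C)(C)C(C)(C)C)[C@H]2OC(=O)[C@H](C)[C@H]2C(=O)CBr | intermediate
40 | bromo[(1-{(2S,3R,4R)-2-[(R)-{(2R,5R)-5-[(2R,5E)-6-bromohept-5-en-2-yl]-2-methyloxolan-2-yl}(tert-butyldimethylsilyloxy)methyl]-4-methyl-5-oxooxolan-3-yl}ethenyl)oxy]zinc (zinc enolate of 39) | C/C(Br)=C\CC[C@@H](C)[C@H]1CC[C@@](C)(O1)[C@H](O[Si](C)(C)C(C)(C)C)[C@H]2OC(=O)[C@H](C)[C@H]2C(=C)O[Zn]Br | intermediate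
41 | tert-butyldimethylsilyl ether of 42 at the secondary hydroxyl (closed 14-membered ring, configuration as in 42) | C/C1=C\CC[C@@H](C)[C@H]2CC[C@@](C)(O2)[C@H](O[Si](C)(C)C(C)(C)C)[C@H]2OC(=O)[C@H](C)[C@H]2C(=O)C1 | intermediate
42 | CNP0386136.3: 14-membered β,γ-unsaturated keto carbocycle with (E)-trisubstituted alkene, bridged by a trans-2,5-oxolane and cis-fused to an α-methyl-γ-butyrolactone; carbinol R, oxolane C2 R and C5 R, side-chain methyl carbon R, lactone C3 R, C4 R, C5 S | C/C1=C\CC[C@@H](C)[C@H]2CC[C@@](C)(O2)[C@H](O)[C@H]2OC(=O)[C@H](C)[C@H]2C(=O)C1 | target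

**Totals**
Total step count: 19. Longest linear sequence: 12 steps (1, 2, 5, 6, 7, 8, 14, 15, 16, 17, 18, 19; the branch 3, 4 is equally long), which is 63% of the total.

**Steps most likely to fail and their fallbacks**

Step 18, the new macrocyclisation. It may give oligomers, simple reduction to the methyl ketone, or elimination of the β-acyloxy ketone if the enolate equilibrates. The fallback uses only known chemistry, sets out from acid 36 and comes back at 41. Acid 36 is converted as in step 17 into acid chloride 37, which is acylated onto (2-methylallyl)trimethylsilane (TiCl4, CH2Cl2, −78 °C) to give the methallyl ketone (3R,4R,5S)-5-[(R)-{(2R,5R)-5-[(2R,5E)-6-bromohept-5-en-2-yl]-2-methyloxolan-2-yl}(tert-butyldimethylsilyloxy)methyl]-3-methyl-4-(3-methylbut-3-enoyl)oxolan-2-one F1. The alkenyl bromide is then reduced with Bu3SnH and Pd(PPh3)4 (THF, 23 °C) to (3R,4R,5S)-5-[(R)-(tert-butyldimethylsilyloxy){(2R,5R)-5-[(2R,5Z)-hept-5-en-2-yl]-2-methyloxolan-2-yl}methyl]-3-methyl-4-(3-methylbut-3-enoyl)oxolan-2-one F2. Ring-closing metathesis of F2 (second-generation Hoveyda–Grubbs catalyst, toluene, 80 °C, 1 mM) expels propene and closes the trisubstituted alkene to 41. Unlike the coupling, this route does not fix the alkene geometry, so the (E)-isomer must be separated from any (Z)-isomer.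

Step 5, the anti-aldol with the β-iodoenal. Aldehyde 4 is a vinylogous acyl iodide and may isomerise or be attacked by Et3N during the long reaction at 23 °C. The fallback brings in iodine only after the aldol; it sets out from 1 (with 8) and comes back at 11. Alcohol 1 is trans-hydrosilylated (Et3SiH, [Cp*Ru(MeCN)3]PF6, CH2Cl2) to (Z)-3-(triethylsilyl)but-2-en-1-ol F3 and oxidised (MnO2) to (Z)-3-(triethylsilyl)but-2-enal F4, which is inert to the amine. The same MgCl2-catalysed anti-aldol with 8 gives methyl (3R,4S,5Z)-3-{[(4S)-4-benzyl-2-oxo-1,3-oxazolidin-3-yl]carbonyl}-6-(triethylsilyl)-4-[(trimethylsilyl)oxy]hept-5-enoate F5. Dilute acid gives methyl (3R,4S,5Z)-3-{[(4S)-4-benzyl-2-oxo-1,3-oxazolidin-3-yl]carbonyl}-4-hydroxy-6-(triethylsilyl)hept-5-enoate F6, which lactonises to (4S)-4-benzyl-3-{[(2S,3R)-5-oxo-2-[(Z)-2-(triethylsilyl)prop-1-en-1-yl]oxolan-3-yl]carbonyl}-1,3-oxazolidin-2-one F7. Iododesilylation of F7 with retention (N-iodosuccinimide, (CF3)2CHOH, 0 °C) returns 11.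

Step 15, the reagent-controlled epoxidation. The alkene is deactivated by the allylic lactone oxygen and the facial selectivity of the dioxirane on this (Z)-trisubstituted alkene is not assured. The fallback replaces the undirected dioxirane by a hydroxyl-directed metal-catalysed epoxidation; it sets out from 31 and comes back at 33. Compound 31 is treated with Hf(Ot-Bu)4, a C2-symmetric chiral bishydroxamic acid ligand and cumene hydroperoxide (toluene, 0 °C). The hafnium alkoxide of the bishomoallylic hydroxyl selects this alkene and the ligand sets the face, giving the same epoxide 32, which cyclises with CSA to 33.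

**Further compounds**
F1 | step 18 | (3R,4R,5S)-5-[(R)-{(2R,5R)-5-[(2R,5E)-6-bromohept-5-en-2-yl]-2-methyloxolan-2-yl}(tert-butyldimethylsilyloxy)methyl]-3-methyl-4-(3-methylbut-3-enoyl)oxolan-2-one | C/C(Br)=C\CC[C@@H](C)[C@H]1CC[C@@](C)(O1)[C@H](O[Si](C)(C)C(C)(C)C)[C@H]2OC(=O)[C@H](C)[C@H]2C(=O)CC(C)=C
F2 | step 18 | (3R,4R,5S)-5-[(R)-(tert-butyldimethylsilyloxy){(2R,5R)-5-[(2R,5Z)-hept-5-en-2-yl]-2-methyloxolan-2-yl}methyl]-3-methyl-4-(3-methylbut-3-enoyl)oxolan-2-one | C/C=C\CC[C@@H](C)[C@H]1CC[C@@](C)(O1)[C@H](O[Si](C)(C)C(C)(C)C)[C@H]2OC(=O)[C@H](C)[C@H]2C(=O)CC(C)=C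
F3 | step 5 | (Z)-3-(triethylsilyl)but-2-en-1-ol | CC[Si](CC)(CC)/C(C)=C\CO
F4 | step 5 | (Z)-3-(triethylsilyl)but-2-enal | CC[Si](CC)(CC)/C(C)=C\C=O
F5 | step 5 | methyl (3R,4S,5Z)-3-{[(4S)-4-benzyl-2-oxo-1,3-oxazolidin-3-yl]carbonyl}-6-(triethylsilyl)-4-[(trimethylsilyl)oxy]hept-5-enoate | CC[Si](CC)(CC)/C(C)=C\[C@@H](O[Si](C)(C)C)[C@@H](CC(=O)OC)C(=O)N1[C@@H](Cc2ccccc2)COC1=O
F6 | step 5 | methyl (3R,4S,5Z)-3-{[(4S)-4-benzyl-2-oxo-1,3-oxazolidin-3-yl]carbonyl}-4-hydroxy-6-(triethylsilyl)hept-5-enoate | CC[Si](CC)(CC)/C(C)=C\[C@@H](O)[C@@H](CC(=O)OC)C(=O)N1[C@@H](Cc2ccccc2)COC1=O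
F7 | step 5 | (4S)-4-benzyl-3-{[(2S,3R)-5-oxo-2-[(Z)-2-(triethylsilyl)prop-1-en-1-yl]oxolan-3-yl]carbonyl}-1,3-oxazolidin-2-one | CC[Si](CC)(CC)/C(C)=C\[C@H]1OC(=O)C[C@H]1C(=O)N2[C@@H](Cc3ccccc3)COC2=O
F0 | step 15 | none | none
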